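**Retrosynthetic overview**

- Target 19 (3,4,7-tribromo-2-chloro-1H-indole): C3–Br goes on last by electrophilic bromination, and C2–Cl comes from C2 lithiation/chlorination of an N-sulfonyl-4,7-dibromoindole, itself reached from the indole-2-carboxylate by saponification and protodecarboxylation.
- Key disconnection: N1–C7a and C2–C3 of the pyrrole ring, cut back to an ortho-fluorobenzaldehyde and an N-tosylglycinate (fluoride displacement, then aldol condensation).
- Feature the strategy rests on: C7a carries N1 and lies between C7–Br and C3a, and C3a carries C3. An aldehyde carbon (future C3) ortho to an activated C–F (future C7a) on a benzene ring that already holds both bromines (future C4 and C7) maps onto this exactly.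
- Ring order: the benzene ring is bought with both bromines in place; the pyrrole ring is the only ring formed (step 3).

Key step: step 3

Remark: LDA is taken as the commercial solution; the target has no stereocentre, and the stereocentres of the transient intermediates 3 and 9 are lost in the same step in which they form.

**Route**

Step 1
Reactants: 1 1,4-dibromo-2-fluorobenzene
Product: 4 3,6-dibromo-2-fluorobenzaldehyde, via 3,6-dibromo-2-fluorophenyllithium 2 (not isolated), via lithium hemiaminal alkoxide 3 (not isolated)
Conditions: LDA, THF, −78 °C; DMF, −78 °C; aq. HCl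
Reagents that add atoms: N,N-dimethylformamide, CN(C)C=O
Why: Directed ortho-lithiation then formylation: the C–H flanked by fluorine and bromine is the most acidic, so the lithium amide should metalate there at −78 °C without bromine–lithium exchange, and aryllithium 2 adds to DMF to give alkoxide 3, which collapses to the aldehyde on acidic work-up.

Step 2
Reactants: 5 glycine ethyl ester hydrochloride; 6 p-toluenesulfonyl chloride
Product: 7 ethyl N-tosylglycinate (ethyl N-[(4-methylphenyl)sulfonyl]glycinate)
Conditions: Et3N, CH2Cl2, 0 °C to rt
Reagents that add atoms: none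
Why: N-sulfonylation of a primary amine with a sulfonyl chloride; triethylamine frees the amine from its salt and takes up the HCl, and the ethyl ester is untouched under these anhydrous conditions.

Step 3
Reactants: 4 3,6-dibromo-2-fluorobenzaldehyde; 7 ethyl N-tosylglycinate
Product: 10 ethyl 4,7-dibromo-1-tosyl-1H-indole-2-carboxylate, via N-aryl-N-tosylglycinate 8 (not isolated), via 3-hydroxyindoline 9 (not isolated)
Conditions: K2CO3, DMF, 90 °C
Reagents that add atoms: none
Why: K2CO3 deprotonates the sulfonamide N–H of 7, the nitrogen anion adds to the fluorine-bearing carbon of 4 (activated by the ortho formyl group), and loss of fluoride from the Meisenheimer adduct forms N1–C7a and gives 8. The α-carbon of 8, acidified by the ester and the N-sulfonyl group, is then deprotonated and adds to the neighbouring aldehyde in a 5-(enolexo)-exo-trig aldol closure that forms C2–C3 and gives 9, and E1cB loss of water through the ester enolate aromatizes the pyrrole ring, the only ring closed. The closest known reactions are the base-mediated domino fluoride displacement/aldol condensation of 2-fluorobenzaldehydes with thioglycolates or N-substituted glycinates, and the K2CO3-mediated closure of N-(2-formylaryl)-N-sulfonylglycinates to 1-sulfonylindole-2-carboxylates. No stereocentre is kept, since the two of 9 are erased by the dehydration. The selectivity needed is displacement of fluoride and not of the C6 bromine, which is also ortho to the aldehyde; it is secured because the rate-determining addition of an addition–elimination substitution is far faster at C–F than at C–Br, and no metal is present that could insert into the aryl bromides. Any N-detosylated ester formed in the pot is harmless, because step 4 removes the tosyl group in any case.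

Step 4
Reactants: 10 ethyl 4,7-dibromo-1-tosyl-1H-indole-2-carboxylate
Product: 12 4,7-dibromo-1H-indole-2-carboxylic acid, via sodium 4,7-dibromo-1H-indole-2-carboxylate 11 (not isolated)
Conditions: NaOH, EtOH/THF/H2O, 70 °C; aq. HCl to pH 2
Reagents that add atoms: sodium hydroxide, [Na+].[OH-]
Why: Ester saponification with concurrent N-desulfonylation: hydroxide also attacks the sulfur of the N-tosyl group, whose indolide leaving group is stabilized by the 2-carboxyl group and the two bromines, so both groups should be removed in one operation while the aryl bromides stay inert.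

Step 5
Reactants: 12 4,7-dibromo-1H-indole-2-carboxylic acid
Product: 13 4,7-dibromo-1H-indole
Conditions: Ag2CO3 (10 mol %), AcOH (cat.), DMSO, 120 °C
Reagents that add atoms: none
Why: Silver-catalysed protodecarboxylation of a heteroaromatic 2-carboxylic acid: the carboxylate of monovalent silver should extrude CO2 and the C2 position is then protonated by acetic acid, while monovalent silver does not insert into aryl C–Br bonds.

Step 6
Reactants: 13 4,7-dibromo-1H-indole
Product: 15 4,7-dibromo-1-(phenylsulfonyl)-1H-indole, via sodium 4,7-dibromoindol-1-ide 14 (not isolated)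
Conditions: NaH, THF, 0 °C; PhSO2Cl, 0 °C to rt
Reagents that add atoms: benzenesulfonyl chloride, O=S(=O)(Cl)c1ccccc1
Why: N-sulfonylation of the sodium indolide, which reacts at nitrogen with the hard sulfonyl electrophile; the sulfonyl group installs the directing and acidifying group needed for C2 metalation.

Step 7
Reactants: 15 4,7-dibromo-1-(phenylsulfonyl)-1H-indole
Product: 17 4,7-dibromo-2-chloro-1-(phenylsulfonyl)-1H-indole, via 2-lithioindole 16 (not isolated)
Conditions: LDA, THF, −78 °C; C2Cl6, −78 °C to rt
Reagents that add atoms: hexachloroethane, ClC(Cl)(Cl)C(Cl)(Cl)Cl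
Why: Directed C2 lithiation of an N-sulfonylindole then electrophilic chlorination: the lithium amide removes the sulfonyl-activated C2–H (the most acidic C–H) without bromine–lithium exchange, and 16 takes a chlorine from hexachloroethane with loss of tetrachloroethylene.

Step 8
Reactants: 17 4,7-dibromo-2-chloro-1-(phenylsulfonyl)-1H-indole
Product: 18 4,7-dibromo-2-chloro-1H-indole
Conditions: TBAF, THF, 60 °C; aq. NH4Cl
Reagents that add atoms: none
Why: N-desulfonylation by fluoride attack at sulfur, releasing the halogen-stabilized indolide, which is protonated on work-up; the conditions are non-reducing and should leave C–Cl and C–Br bonds alone.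

Step 9
Reactants: 18 4,7-dibromo-2-chloro-1H-indole
Product: 19 3,4,7-tribromo-2-chloro-1H-indole (target)
Conditions: NBS, DMF, 0 °C to rt, dark
Reagents that add atoms: N-bromosuccinimide, O=C1CCC(=O)N1Br
Why: Electrophilic aromatic bromination at C3, the only free position of the pyrrole ring and the most nucleophilic carbon of an N–H indole, while the benzene ring is deactivated by its two bromines.

**Compound list**

1 | 1,4-dibromo-2-fluorobenzene | Fc1cc(Br)ccc1Br | starting material
2 | 3,6-dibromo-2-fluorophenyllithium | [Li]c1c(F)c(Br)ccc1Br | intermediate (not isolated)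
3 | lithium (3,6-dibromo-2-fluorophenyl)(dimethylamino)methanolate, racemic | [Li+].[O-]C(N(C)C)c1c(F)c(Br)ccc1Br | intermediate (not isolated)
4 | 3,6-dibromo-2-fluorobenzaldehyde | O=Cc1c(F)c(Br)ccc1Br | intermediate
5 | glycine ethyl ester hydrochloride | CCOC(=O)CN.Cl | starting material
6 | p-toluenesulfonyl chloride | Cc1ccc(cc1)S(=O)(=O)Cl | starting material
7 | ethyl N-tosylglycinate | CCOC(=O)CNS(=O)(=O)c1ccc(C)cc1 | intermediate
8 | ethyl N-(3,6-dibromo-2-formylphenyl)-N-tosylglycinate | CCOC(=O)CN(c1c(C=O)c(Br)ccc1Br)S(=O)(=O)c1ccc(C)cc1 | intermediate (not isolated)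
9 | ethyl 4,7-dibromo-3-hydroxy-1-tosylindoline-2-carboxylate, mixture of diastereomers, racemic | CCOC(=O)C1C(O)c2c(Br)ccc(Br)c2N1S(=O)(=O)c1ccc(C)cc1 | intermediate (not isolated)
10 | ethyl 4,7-dibromo-1-tosyl-1H-indole-2-carboxylate | CCOC(=O)c1cc2c(Br)ccc(Br)c2n1S(=O)(=O)c1ccc(C)cc1 | intermediate
11 | sodium 4,7-dibromo-1H-indole-2-carboxylate | [Na+].[O-]C(=O)c1cc2c(Br)ccc(Br)c2[nH]1 | intermediate (not isolated)
12 | 4,7-dibromo-1H-indole-2-carboxylic acid | OC(=O)c1cc2c(Br)ccc(Br)c2[nH]1 | intermediate
13 | 4,7-dibromo-1H-indole | Brc1ccc(Br)c2[nH]ccc12 | intermediate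
14 | sodium 4,7-dibromoindol-1-ide | [Na+].Brc1ccc(Br)c2[n-]ccc12 | intermediate (not isolated)
15 | 4,7-dibromo-1-(phenylsulfonyl)-1H-indole | Brc1ccc(Br)c2c1ccn2S(=O)(=O)c1ccccc1 | intermediate
16 | 4,7-dibromo-2-lithio-1-(phenylsulfonyl)-1H-indole | [Li]c1cc2c(Br)ccc(Br)c2n1S(=O)(=O)c1ccccc1 | intermediate (not isolated)
17 | 4,7-dibromo-2-chloro-1-(phenylsulfonyl)-1H-indole | Clc1cc2c(Br)ccc(Br)c2n1S(=O)(=O)c1ccccc1 | intermediate
18 | 4,7-dibromo-2-chloro-1H-indole | Clc1cc2c(Br)ccc(Br)c2[nH]1 | intermediate
19 | 3,4,7-tribromo-2-chloro-1H-indole | Clc1[nH]c2c(Br)ccc(Br)c2c1Br | target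

**Step count**

Total steps: 9. Longest linear sequence: 8 (steps 1, 3–9; the glycinate branch through step 2 is equally long).

**Steps most likely to fail**

Step 3 (key step). The bulky secondary sulfonamide anion may displace fluoride only slowly at a carbon flanked by formyl and bromine. That would leave the aldehyde exposed to base-induced degradation, or let the aldol adduct lose p-toluenesulfinate instead of water. Fallback: the aryl C–N bond is made first with a small primary sulfonamide and the glycinate carbon is attached afterwards. Setting out from 4, fluoride is displaced with p-toluenesulfonamide (K2CO3, DMSO, 90 °C) to give N-(3,6-dibromo-2-formylphenyl)-4-methylbenzenesulfonamide F1. N-Alkylation of F1 with ethyl bromoacetate (K2CO3, DMF, 70 °C) leads through 8 and 9 by the established closure of 2-(sulfonylamino)benzaldehydes, and the route is rejoined at 10.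

Step 7. Metalation of the benzene ring ortho to a bromine, bromine migration between lithiated positions, or aryne formation on warming may compete with C2 lithiation and give mixtures of chlorinated products. Fallback without any organolithium: setting out from 13, chlorination with N-chlorosuccinimide (DMF, 0 °C) should give 4,7-dibromo-3-chloro-1H-indole F2. Acid hydrolysis of F2 (H3PO4, 2-methoxyethanol, 100 °C) should give 4,7-dibromoindolin-2-one F3, and chlorodehydration of this lactam with POCl3 (90 °C) should give 18, where the route is rejoined before step 9. Steps 6 to 8 are then not needed.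

Step 8. The free N–H 2-chloroindole with an open C3 position may oxidize, oligomerize or hydrolyse towards the oxindole during desulfonylation or isolation. Fallback by reordering, so that this species is never handled: setting out from 17, bromination at C3 with Br2 (AcOH, 50 °C) should give 3,4,7-tribromo-2-chloro-1-(phenylsulfonyl)-1H-indole F4. Desulfonylation of F4 (TBAF, THF, 60 °C; aq. NH4Cl) delivers the more robust 2,3-dihaloindole directly, and the route comes back at 19.

**Further compounds**

F1 | step 3 | N-(3,6-dibromo-2-formylphenyl)-4-methylbenzenesulfonamide | O=Cc1c(Br)ccc(Br)c1NS(=O)(=O)c1ccc(C)cc1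
F2 | step 7 | 4,7-dibromo-3-chloro-1H-indole | Clc1c[nH]c2c(Br)ccc(Br)c12
F3 | step 7 | 4,7-dibromoindolin-2-one | O=C1Cc2c(Br)ccc(Br)c2N1
F4 | step 8 | 3,4,7-tribromo-2-chloro-1-(phenylsulfonyl)-1H-indole | Clc1c(Br)c2c(Br)ccc(Br)c2n1S(=O)(=O)c1ccccc1
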